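**Retrosynthetic overview**

1. The target is 2-methyl-1,4-naphthoquinone with an all-E nonaprenyl chain whose units II and III are saturated (7'R,11'S; chain numbered C1'–C36' from the ring CH2). No ring is formed in the route: the naphthalene core comes from menadione, is masked as its 1,4-dimethyl ether and is re-oxidised by Ce(IV) in the last step.
2. Key disconnection C16'–C17': the CH2–CH2 σ-bond at the centre of the open-chain 1,5-diene C14'=C15'–C16'–C17'–C18'=C19'. Both carbons are allylic (C16' is the E-"methyl" carbon on C15', C17' is C1 of the geranylfarnesyl unit), so one is used as an allylbarium and the other as an allylic bromide in an α,α'-selective allyl–allyl coupling. This is a polarity-reversed copy of the biosynthetic head-to-tail prenyl transfer (C25 to C30) that forms the same bond.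
3. C25 half: all-E geranylfarnesyl chloride from (2E,6E)-farnesyl chloride and an 8-bromogeranyl silyl ether by the same allylbarium coupling.
4. Arene–C20 half: C1'–C2' by Ni(0) coupling of a benzylic chloride with the alkenylalane from Zr-catalysed carboalumination of a C18 alkyne (sets C2'=C3' as E); C8'–C9' and C5'–C6' by Cu-catalysed Grignard couplings; C11' and C7' from the chiral pool; C16' oxygenated by SeO2.
5. Order: arene chloride and chiral alkyne, then arene–C20 allylic bromide; C25 chloride; fragment union; oxidative demethylation.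

Key step: step 16

Assumption: (R)-citronellyl bromide, (S)-3-bromo-2-methylpropan-1-ol, (2E,6E)-farnesyl chloride and 4-bromo-1-(trimethylsilyl)but-1-yne are taken as catalogue compounds of high enantiomeric and geometric purity.

**Route**

Step 1
Reactants: 1 menadione (2-methylnaphthalene-1,4-dione)
Product: 3 1,4-dimethoxy-2-methylnaphthalene, via menadiol 2 (not isolated)
Conditions: Na2S2O4, THF/H2O, rt, N2; then KOH (aq), Me2SO4, Bu4NBr (cat.), rt
Reagents that add atoms: dimethyl sulfate, COS(=O)(=O)OC
Why: Dithionite reduces the quinone to the air-sensitive hydroquinone 2, whose two phenoxides are O-methylated in the same pot (reductive methylation, Williamson-type etherification), which masks the quinone against the organometallic steps that follow.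

Step 2
Reactants: 3 1,4-dimethoxy-2-methylnaphthalene
Product: 4 2-(chloromethyl)-1,4-dimethoxy-3-methylnaphthalene
Conditions: (CH2O)n, HCl (g), conc. HCl/AcOH, rt to 40 °C
Reagents that add atoms: formaldehyde (as paraformaldehyde), C=O; hydrogen chloride, Cl
Why: Blanc chloromethylation, an electrophilic aromatic substitution, should occur at C3, the only free position of the doubly alkoxy-activated ring, and gives the benzylic chloride needed for the nickel coupling.

Step 3
Reactants: 5 (S)-3-bromo-2-methylpropan-1-ol
Product: 6 (S)-1-bromo-3-chloro-2-methylpropane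
Conditions: PPh3, CCl4, CH2Cl2, 0 °C to rt
Reagents that add atoms: carbon tetrachloride, ClC(Cl)(Cl)Cl
Why: Appel chlorination replaces the primary hydroxyl by chloride at a CH2 group under neutral conditions, so the neighbouring stereocentre is untouched and a bromide/chloride pair of graded reactivity results.

Step 4
Reactants: 6 (S)-1-bromo-3-chloro-2-methylpropane; 7 (R)-citronellyl bromide [(6R)-8-bromo-2,6-dimethyloct-2-ene]
Product: 9 (2R,6S)-1-chloro-2,6,10-trimethylundec-9-ene, via (R)-citronellylmagnesium bromide 8 (not isolated)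
Conditions: 7, Mg, THF, 40 °C; then 6 (slight excess), Li2CuCl4 (3 mol%), THF, −20 °C to rt
Reagents that add atoms: none
Why: Copper-catalysed sp3–sp3 Grignard cross-coupling (Kochi type) should take place only at the C–Br bond of 6, the C–Cl bond being inert under these conditions, so both stereocentres (C11' from 7, C7' from 6) come from the chiral pool without any bond to them being made or broken.

Step 5
Reactants: 9 (2R,6S)-1-chloro-2,6,10-trimethylundec-9-ene; 10 4-bromo-1-(trimethylsilyl)but-1-yne
Product: 12 trimethyl[(6R,10S)-6,10,14-trimethylpentadec-13-en-1-yn-1-yl]silane, via Grignard reagent 11 (not isolated)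
Conditions: 9, Mg (BrCH2CH2Br-activated), THF, reflux; then 10, Li2CuCl4 (5 mol%), THF/NMP, −20 °C to rt
Reagents that add atoms: none
Why: The chloride is converted into its Grignard reagent and joined to the primary homopropargylic bromide by the same copper-catalysed sp3–sp3 coupling, the silyl cap keeping the acetylenic C–H away from the basic organomagnesium.

Step 6
Reactants: 12 trimethyl[(6R,10S)-6,10,14-trimethylpentadec-13-en-1-yn-1-yl]silane
Product: 13 (6R,10S)-6,10,14-trimethylpentadec-13-en-1-yne
Conditions: K2CO3 (cat.), MeOH, rt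
Reagents that add atoms: none
Why: Carbonate-catalysed methanolysis of the alkynyl C–Si bond (protiodesilylation) frees the terminal alkyne without affecting the olefin or the stereocentres.

Step 7
Reactants: 13 (6R,10S)-6,10,14-trimethylpentadec-13-en-1-yne; 4 2-(chloromethyl)-1,4-dimethoxy-3-methylnaphthalene
Product: 15 1,4-dimethoxy-2-methyl-3-[(2E,7R,11S)-3,7,11,15-tetramethylhexadeca-2,14-dien-1-yl]naphthalene, via (E)-alkenylalane 14 (not isolated)
Conditions: Me3Al (2 equiv), Cp2ZrCl2 (0.2 equiv), CH2Cl2, 0 °C to rt; then 4, Ni(0) (3 mol%, from NiCl2(PPh3)2/n-BuLi), THF, rt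
Reagents that add atoms: trimethylaluminium, C[Al](C)C
Why: Zirconium-catalysed syn-methylalumination of the terminal alkyne (Negishi carboalumination) puts methyl on the internal carbon and aluminium cis to it, and the (E)-alkenylalane is then cross-coupled with retention with the benzylic chloride under Ni(0) catalysis, a combination established for protected polyprenyl hydroquinones, so C2'=C3' should form as the E isomer.

Step 8
Reactants: 15 1,4-dimethoxy-2-methyl-3-[(2E,7R,11S)-3,7,11,15-tetramethylhexadeca-2,14-dien-1-yl]naphthalene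
Product: 16 (2E,6S,10R,14E)-16-(1,4-dimethoxy-3-methylnaphthalen-2-yl)-2,6,10,14-tetramethylhexadeca-2,14-dien-1-ol
Conditions: SeO2 (0.3 equiv), t-BuOOH (2 equiv), salicylic acid (0.1 equiv), CH2Cl2, 0 °C to rt
Reagents that add atoms: tert-butyl hydroperoxide, CC(C)(C)OO; selenium dioxide, O=[Se]=O
Why: Catalytic selenium dioxide allylic oxidation (Riley type: ene reaction, then [2,3]-sigmatropic shift) attacks the E-methyl group of the terminal isopropylidene unit in preference to the more hindered internal olefin, as known for aryl-oligoprenyl hydroquinone ethers, and so should place the hydroxyl on C16' with C14'=C15' as E.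

Step 9
Reactants: 16 (2E,6S,10R,14E)-16-(1,4-dimethoxy-3-methylnaphthalen-2-yl)-2,6,10,14-tetramethylhexadeca-2,14-dien-1-ol
Product: 17 2-[(2E,7R,11S,14E)-16-bromo-3,7,11,15-tetramethylhexadeca-2,14-dien-1-yl]-1,4-dimethoxy-3-methylnaphthalene
Conditions: PBr3 (0.4 equiv), Et2O, −10 °C
Reagents that add atoms: phosphorus tribromide, BrP(Br)Br
Why: Phosphorus tribromide converts the primary 2-methylallylic alcohol into the primary allylic bromide by SN2 displacement of its phosphite ester at low temperature, without allylic transposition or loss of olefin geometry.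

Step 10
Reactants: 18 geraniol
Product: 19 tert-butyl{[(2E)-3,7-dimethylocta-2,6-dien-1-yl]oxy}diphenylsilane
Conditions: TBDPSCl, imidazole, CH2Cl2, rt
Reagents that add atoms: tert-butyl(chloro)diphenylsilane, CC(C)(C)[Si](Cl)(c1ccccc1)c1ccccc1
Why: Silylation of the primary allylic alcohol gives an ether that survives the allylbarium step and also deactivates the C2=C3 olefin towards the following allylic oxidation.

Step 11
Reactants: 19 tert-butyl{[(2E)-3,7-dimethylocta-2,6-dien-1-yl]oxy}diphenylsilane
Product: 20 (2E,6E)-8-[(tert-butyldiphenylsilyl)oxy]-2,6-dimethylocta-2,6-dien-1-ol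
Conditions: SeO2 (0.3 equiv), t-BuOOH (2 equiv), salicylic acid (0.1 equiv), CH2Cl2, 0 °C to rt
Reagents that add atoms: tert-butyl hydroperoxide, CC(C)(C)OO; selenium dioxide, O=[Se]=O
Why: The same selenium dioxide allylic oxidation should hydroxylate the E-methyl group of the terminal olefin, which is both more electron-rich and less hindered than the olefin next to the silyloxy group, giving the (6E)-alcohol.

Step 12
Reactants: 20 (2E,6E)-8-[(tert-butyldiphenylsilyl)oxy]-2,6-dimethylocta-2,6-dien-1-ol
Product: 21 {[(2E,6E)-8-bromo-3,7-dimethylocta-2,6-dien-1-yl]oxy}(tert-butyl)diphenylsilane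
Conditions: CBr4, PPh3, CH2Cl2, 0 °C
Reagents that add atoms: carbon tetrabromide, BrC(Br)(Br)Br
Why: Appel bromination under neutral conditions gives the primary allylic bromide without cleaving the silyl ether or isomerising either olefin.

Step 13
Reactants: 21 {[(2E,6E)-8-bromo-3,7-dimethylocta-2,6-dien-1-yl]oxy}(tert-butyl)diphenylsilane; 22 (2E,6E)-farnesyl chloride
Product: 24 tert-butyl{[(2E,6E,10E,14E)-3,7,11,15,19-pentamethylicosa-2,6,10,14,18-pentaen-1-yl]oxy}diphenylsilane, via farnesylbarium chloride 23 (not isolated)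
Conditions: BaI2, Li biphenylide (2 equiv, from Li and biphenyl), THF, rt; 22, −78 °C; then 21, THF, −78 °C
Reagents that add atoms: none
Why: Rieke barium inserts into the allylic C–Cl bond at −78 °C to give a configurationally stable σ-allylbarium that couples with the allylic bromide α to α' with retention of both E geometries (allylbarium cross-coupling, the reaction type of the key step), which should give the all-E C25 chain in one operation.

Step 14
Reactants: 24 tert-butyl{[(2E,6E,10E,14E)-3,7,11,15,19-pentamethylicosa-2,6,10,14,18-pentaen-1-yl]oxy}diphenylsilane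
Product: 25 (2E,6E,10E,14E)-geranylfarnesol [(2E,6E,10E,14E)-3,7,11,15,19-pentamethylicosa-2,6,10,14,18-pentaen-1-ol]
Conditions: Bu4NF, THF, 0 °C to rt
Reagents that add atoms: none
Why: Fluoride-induced desilylation frees the primary allylic alcohol and leaves the five olefins untouched.

Step 15
Reactants: 25 (2E,6E,10E,14E)-geranylfarnesol
Product: 26 (2E,6E,10E,14E)-1-chloro-3,7,11,15,19-pentamethylicosa-2,6,10,14,18-pentaene (geranylfarnesyl chloride)
Conditions: NCS, Me2S, CH2Cl2, −40 °C to 0 °C
Reagents that add atoms: N-chlorosuccinimide, O=C1CCC(=O)N1Cl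
Why: Corey–Kim chlorination converts the allylic alcohol into the primary allylic chloride through an alkoxysulfonium ion that chloride displaces by SN2, without allylic rearrangement or E/Z isomerisation.

Step 16
Reactants: 17 2-[(2E,7R,11S,14E)-16-bromo-3,7,11,15-tetramethylhexadeca-2,14-dien-1-yl]-1,4-dimethoxy-3-methylnaphthalene; 26 geranylfarnesyl chloride
Product: 28 1,4-dimethoxy-2-methyl-3-[(2E,7R,11S,14E,18E,22E,26E,30E)-3,7,11,15,19,23,27,31,35-nonamethylhexatriaconta-2,14,18,22,26,30,34-heptaen-1-yl]naphthalene, via geranylfarnesylbarium chloride 27 (not isolated)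
Conditions: BaI2, Li biphenylide (2 equiv, from Li and biphenyl), THF, rt; 26 (1.5 equiv), −78 °C; then 17, THF, −78 °C
Reagents that add atoms: none
Why: Rieke barium inserts into the allylic C–Cl bond of 26 at −78 °C to give the σ-bonded allylbarium 27, which at this temperature neither migrates to its tertiary (γ, C19') form nor loses the 18'E geometry, and which then displaces bromide from the primary allylic CH2Br (C16') of 17 in a direct SN2 reaction that creates the C16'–C17' bond and with it the complete C45 side chain. The closest known reaction type is the α,α'-selective, geometry-retaining cross-coupling of γ,γ-disubstituted allylbarium reagents with allylic bromides used to join oligoprenyl units head-to-tail, and the event is a polarity-reversed copy of the prenyl transfer that forms this bond in the biosynthesis of the chain. No ring is closed and no stereocentre is created; C7' and C11' are remote sp3 centres that are not touched. The step needs α-attack at the nucleophile, SN2 instead of SN2' at the electrophile, retention of all six stereodefined E olefins and inertness of the arene: the first is secured by the non-fluxional Ba–C bond at −78 °C and the fully substituted γ-carbon, the second by the unhindered primary bromide whose γ-carbon (C14') carries the chain, the third by the absence of any acid or radical pathway, and the last by masking the quinone as its dimethyl ether, which offers the basic reagent neither a carbonyl group nor an acidic proton. Complete formation of 27 before 17 is added should keep Wurtz homo-coupling low.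

Step 17
Reactants: 28 1,4-dimethoxy-2-methyl-3-[(2E,7R,11S,14E,18E,22E,26E,30E)-3,7,11,15,19,23,27,31,35-nonamethylhexatriaconta-2,14,18,22,26,30,34-heptaen-1-yl]naphthalene
Product: 29 2-methyl-3-[(2E,7R,11S,14E,18E,22E,26E,30E)-3,7,11,15,19,23,27,31,35-nonamethylhexatriaconta-2,14,18,22,26,30,34-heptaen-1-yl]naphthalene-1,4-dione (CNP0265071.1)
Conditions: (NH4)2Ce(NO3)6 (2.5 equiv), MeCN/CH2Cl2/H2O, 0 °C
Reagents that add atoms: water, O
Why: Cerium(IV) oxidises the electron-rich 1,4-dimethoxynaphthalene to its radical cation, water adds and methanol is lost at both positions (oxidative demethylation), which should unmask the quinone much faster than the isolated trisubstituted olefins react and involves no stereocentre.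

**Compound list**

1 | menadione (2-methylnaphthalene-1,4-dione) | CC1=CC(=O)c2ccccc2C1=O | starting material
2 | menadiol (2-methylnaphthalene-1,4-diol) | Cc1cc(O)c2ccccc2c1O | intermediate
3 | 1,4-dimethoxy-2-methylnaphthalene | COc1cc(C)c(OC)c2ccccc12 | intermediate
4 | 2-(chloromethyl)-1,4-dimethoxy-3-methylnaphthalene | COc1c(C)c(CCl)c(OC)c2ccccc12 | intermediate
5 | (S)-3-bromo-2-methylpropan-1-ol | BrC[C@@H](C)CO | starting material
6 | (S)-1-bromo-3-chloro-2-methylpropane | BrC[C@@H](C)CCl | intermediate
7 | (R)-citronellyl bromide, (6R)-8-bromo-2,6-dimethyloct-2-ene | CC(C)=CCC[C@@H](C)CCBr | starting material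
8 | (R)-citronellylmagnesium bromide | CC(C)=CCC[C@@H](C)CC[Mg]Br | intermediate
9 | (2R,6S)-1-chloro-2,6,10-trimethylundec-9-ene | CC(C)=CCC[C@@H](C)CCC[C@@H](C)CCl | intermediate
10 | 4-bromo-1-(trimethylsilyl)but-1-yne | C[Si](C)(C)C#CCCBr | starting material
11 | [(2R,6S)-2,6,10-trimethylundec-9-en-1-yl]magnesium chloride | CC(C)=CCC[C@@H](C)CCC[C@@H](C)C[Mg]Cl | intermediate
12 | trimethyl[(6R,10S)-6,10,14-trimethylpentadec-13-en-1-yn-1-yl]silane | CC(C)=CCC[C@@H](C)CCC[C@@H](C)CCCC#C[Si](C)(C)C | intermediate
13 | (6R,10S)-6,10,14-trimethylpentadec-13-en-1-yne | CC(C)=CCC[C@@H](C)CCC[C@@H](C)CCCC#C | intermediate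
14 | dimethyl[(1E,6R,10S)-2,6,10,14-tetramethylpentadeca-1,13-dien-1-yl]alane | CC(C)=CCC[C@@H](C)CCC[C@@H](C)CCC/C(C)=C/[Al](C)C | intermediate
15 | 1,4-dimethoxy-2-methyl-3-[(2E,7R,11S)-3,7,11,15-tetramethylhexadeca-2,14-dien-1-yl]naphthalene | CC(C)=CCC[C@@H](C)CCC[C@@H](C)CCC/C(C)=C/Cc1c(C)c(OC)c2ccccc2c1OC | intermediate
16 | (2E,6S,10R,14E)-16-(1,4-dimethoxy-3-methylnaphthalen-2-yl)-2,6,10,14-tetramethylhexadeca-2,14-dien-1-ol | OC/C(C)=C/CC[C@@H](C)CCC[C@@H](C)CCC/C(C)=C/Cc1c(C)c(OC)c2ccccc2c1OC | intermediate
17 | 2-[(2E,7R,11S,14E)-16-bromo-3,7,11,15-tetramethylhexadeca-2,14-dien-1-yl]-1,4-dimethoxy-3-methylnaphthalene | BrC/C(C)=C/CC[C@@H](C)CCC[C@@H](C)CCC/C(C)=C/Cc1c(C)c(OC)c2ccccc2c1OC | intermediate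
18 | geraniol | CC(C)=CCC/C(C)=C/CO | starting material
19 | tert-butyl{[(2E)-3,7-dimethylocta-2,6-dien-1-yl]oxy}diphenylsilane | CC(C)=CCC/C(C)=C/CO[Si](c1ccccc1)(c1ccccc1)C(C)(C)C | intermediate
20 | (2E,6E)-8-[(tert-butyldiphenylsilyl)oxy]-2,6-dimethylocta-2,6-dien-1-ol | OC/C(C)=C/CC/C(C)=C/CO[Si](c1ccccc1)(c1ccccc1)C(C)(C)C | intermediate
21 | {[(2E,6E)-8-bromo-3,7-dimethylocta-2,6-dien-1-yl]oxy}(tert-butyl)diphenylsilane | BrC/C(C)=C/CC/C(C)=C/CO[Si](c1ccccc1)(c1ccccc1)C(C)(C)C | intermediate
22 | (2E,6E)-farnesyl chloride | CC(C)=CCC/C(C)=C/CC/C(C)=C/CCl | starting material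
23 | [(2E,6E)-farnesyl]barium chloride | CC(C)=CCC/C(C)=C/CC/C(C)=C/C[Ba]Cl | intermediate
24 | tert-butyl{[(2E,6E,10E,14E)-3,7,11,15,19-pentamethylicosa-2,6,10,14,18-pentaen-1-yl]oxy}diphenylsilane | CC(C)=CCC/C(C)=C/CC/C(C)=C/CC/C(C)=C/CC/C(C)=C/CO[Si](c1ccccc1)(c1ccccc1)C(C)(C)C | intermediate
25 | (2E,6E,10E,14E)-geranylfarnesol | CC(C)=CCC/C(C)=C/CC/C(C)=C/CC/C(C)=C/CC/C(C)=C/CO | intermediate
26 | (2E,6E,10E,14E)-geranylfarnesyl chloride | CC(C)=CCC/C(C)=C/CC/C(C)=C/CC/C(C)=C/CC/C(C)=C/CCl | intermediate
27 | [(2E,6E,10E,14E)-geranylfarnesyl]barium chloride | CC(C)=CCC/C(C)=C/CC/C(C)=C/CC/C(C)=C/CC/C(C)=C/C[Ba]Cl | intermediate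
28 | 1,4-dimethoxy-2-methyl-3-[(2E,7R,11S,14E,18E,22E,26E,30E)-3,7,11,15,19,23,27,31,35-nonamethylhexatriaconta-2,14,18,22,26,30,34-heptaen-1-yl]naphthalene | CC(C)=CCC/C(C)=C/CC/C(C)=C/CC/C(C)=C/CC/C(C)=C/CC/C(C)=C/CC[C@@H](C)CCC[C@@H](C)CCC/C(C)=C/Cc1c(C)c(OC)c2ccccc2c1OC | intermediate
29 | 2-methyl-3-[(2E,7R,11S,14E,18E,22E,26E,30E)-3,7,11,15,19,23,27,31,35-nonamethylhexatriaconta-2,14,18,22,26,30,34-heptaen-1-yl]naphthalene-1,4-dione (CNP0265071.1) | CC(C)=CCC/C(C)=C/CC/C(C)=C/CC/C(C)=C/CC/C(C)=C/CC/C(C)=C/CC[C@@H](C)CCC[C@@H](C)CCC/C(C)=C/CC1=C(C)C(=O)c2ccccc2C1=O | target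

**Step count and risks**

Total step count: 17. Longest linear sequence: 9 steps (5 → 6 → 9 → 12 → 13 → 15 → 16 → 17 → 28 → 29; steps 3, 4, 5, 6, 7, 8, 9, 16, 17).

Most likely to fail, first: step 16. What may go wrong is loss of regiocontrol (γ-attack of the allylmetal or SN2' attack on the bromide), Wurtz homo-coupling of either partner, or E/Z scrambling of the allylmetal if the temperature rises. The fallback replaces the allylbarium by a sulfone-stabilised carbanion, whose α-regiochemistry is fixed by the sulfonyl group. It sets out from 26 and 17 and returns at 28. Chloride 26 is treated with sodium p-toluenesulfinate in DMF to give (2E,6E,10E,14E)-geranylfarnesyl p-tolyl sulfone F1. Deprotonation with n-BuLi in THF at −78 °C and alkylation with 17 gives the C17'-sulfonylated coupling product F2 as a mixture of C17' epimers, which is of no consequence. Reductive desulfonylation with LiBHEt3 and catalytic Pd(dppp)Cl2 in THF at 0 °C then gives 28.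

Second: step 8. What may go wrong is competing ene attack at the internal C2'=C3' olefin, over-oxidation beyond the alcohol, and oxidative damage to the electron-rich arene at low conversion. The fallback builds the E-hydroxymethyl olefin by olefination before the arene and the second olefin are present. It sets out from 13 and returns at 16. Ozonolysis of the single olefin of 13 (O3, CH2Cl2/MeOH, −78 °C, dye end-point; Me2S) gives (4S,8R)-4,8-dimethyltridec-12-ynal F3. Wittig olefination with ethyl 2-(triphenylphosphoranylidene)propanoate gives ethyl (2E,6S,10R)-2,6,10-trimethylpentadec-2-en-14-ynoate F4. DIBAL-H reduction at −78 °C gives (2E,6S,10R)-2,6,10-trimethylpentadec-2-en-14-yn-1-ol F5. Carboalumination as in step 7 with one further equivalent of Me3Al, which carries the hydroxyl as its aluminium alkoxide, gives the alkenylalane aluminium alkoxide F6, not isolated. This is coupled with 4 under the Ni(0) conditions of step 7 and gives 16 after aqueous work-up.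

Third: step 5. What may go wrong is dehydrobromination of the homopropargylic bromide by the basic Grignard reagent and slow copper turnover with the β-branched alkylmagnesium chloride. The fallback adds the four carbons as C2 plus C2 by epoxide opening and acetylide alkylation. It sets out from 11 and returns at 13, so that step 6 is not needed. Grignard reagent 11 is added to ethylene oxide (CuI cat., THF, −30 °C) to give (4R,8S)-4,8,12-trimethyltridec-11-en-1-ol F7. Treatment with I2, PPh3 and imidazole gives (4R,8S)-1-iodo-4,8,12-trimethyltridec-11-ene F8. Lithium acetylide–ethylenediamine complex in DMSO then gives 13.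

Further compounds
F1 | step 16 | (2E,6E,10E,14E)-geranylfarnesyl p-tolyl sulfone | CC(C)=CCC/C(C)=C/CC/C(C)=C/CC/C(C)=C/CC/C(C)=C/CS(=O)(=O)c1ccc(C)cc1
F2 | step 16 | 1,4-dimethoxy-2-methyl-3-[(2E,7R,11S,14E,18E,22E,26E,30E)-3,7,11,15,19,23,27,31,35-nonamethyl-17-(4-methylbenzenesulfonyl)hexatriaconta-2,14,18,22,26,30,34-heptaen-1-yl]naphthalene (C17' epimers) | CC(C)=CCC/C(C)=C/CC/C(C)=C/CC/C(C)=C/CC/C(C)=C/C(C/C(C)=C/CC[C@@H](C)CCC[C@@H](C)CCC/C(C)=C/Cc1c(C)c(OC)c2ccccc2c1OC)S(=O)(=O)c1ccc(C)cc1
F3 | step 8 | (4S,8R)-4,8-dimethyltridec-12-ynal | O=CCC[C@@H](C)CCC[C@@H](C)CCCC#C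
F4 | step 8 | ethyl (2E,6S,10R)-2,6,10-trimethylpentadec-2-en-14-ynoate | CCOC(=O)/C(C)=C/CC[C@@H](C)CCC[C@@H](C)CCCC#C
F5 | step 8 | (2E,6S,10R)-2,6,10-trimethylpentadec-2-en-14-yn-1-ol | OC/C(C)=C/CC[C@@H](C)CCC[C@@H](C)CCCC#C
F6 | step 8 | alkenylalane aluminium alkoxide from F5 (dimethylaluminium alkoxide of the C1-dimethylalanyl (1E,14E)-dienol) | C[Al](C)OC/C(C)=C/CC[C@@H](C)CCC[C@@H](C)CCC/C(C)=C/[Al](C)C
F7 | step 5 | (4R,8S)-4,8,12-trimethyltridec-11-en-1-ol | CC(C)=CCC[C@@H](C)CCC[C@@H](C)CCCO
F8 | step 5 | (4R,8S)-1-iodo-4,8,12-trimethyltridec-11-ene | CC(C)=CCC[C@@H](C)CCC[C@@H](C)CCCI
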